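**Assumptions:** (i) (2S)-naringenin is bought as the enantiopure (S) grade and its ee is checked by chiral HPLC, since bulk "naringenin" is often racemic. (ii) tert-Butyl (2-methylbut-3-en-2-yl) carbonate is treated as a catalogue reagent; otherwise it is one step from 2-methylbut-3-en-2-ol and Boc2O. The route is a proposal and has not been run.

## Retrosynthetic overview

1. Sigmoidin B (9) ⇐ 7-O-TIPS ether 8 by buffered fluoride desilylation.
2. 8 ⇐ 6: the 5'-OH comes from IBX ortho-oxygenation of the 4'-phenol, then dithionite reduction.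
3. 6 ⇐ 5: the aryl–prenyl C–C bond comes from an aromatic [3,3] Claisen rearrangement of the 4'-O-(1,1-dimethylallyl) ether; the B ring is para-substituted, so both ortho positions are equivalent and only one regioisomer can form.
4. 5 ⇐ 3 ⇐ 1: Pd π-allyl O-tert-prenylation of the only free reactive phenol, after selective 7-O-silylation of (2S)-naringenin.
5. No ring is formed in the route: rings A, B and C and the single C2 (S) stereocentre are all bought in (2S)-naringenin and carried through non-basic, low-temperature or neutral steps.

## Route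

**Step 1**
Reactants: 1, (2S)-naringenin; 2, triisopropylsilyl chloride
Product: 3, (2S)-5-hydroxy-2-(4-hydroxyphenyl)-7-[(triisopropylsilyl)oxy]chroman-4-one
Conditions: TIPSCl (1.05 equiv), Et3N (1.1 equiv), CH2Cl2/DMF, −10 → 0 °C
Reagents that add atoms: TIPSCl, CC(C)[Si](Cl)(C(C)C)C(C)C
Why: Regioselective phenol silylation – with one equivalent of amine only the most acidic 7-OH (para to the C4 carbonyl) is ionised, the 5-OH is chelated to C=O and the 4'-OH is about 2–3 pKa units weaker, and the 7-phenoxide does not promote ring opening, so C2 is untouched.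

**Step 2**
Reactants: 3, 7-O-TIPS-(2S)-naringenin; 4, tert-butyl (2-methylbut-3-en-2-yl) carbonate
Product: 5, (2S)-5-hydroxy-2-{4-[(2-methylbut-3-en-2-yl)oxy]phenyl}-7-[(triisopropylsilyl)oxy]chroman-4-one
Conditions: 4 (1.3 equiv), Pd(PPh3)4 (5 mol %), THF, 0 °C, 1–2 h, Ar
Reagents that add atoms: tert-butyl (2-methylbut-3-en-2-yl) carbonate, C=CC(C)(C)OC(=O)OC(C)(C)C (delivers the C5H9 unit; CO2 and t-BuOH are lost)
Why: Tsuji–Trost decarboxylative O-allylation – the 1,1-dimethyl-π-allyl-Pd cation is captured by the 4'-phenoxide at the tertiary terminus under kinetic control at 0 °C, with no external base, so the flavanone is not opened or racemised and the chelated 5-OH does not compete.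

**Step 3**
Reactants: 5, the 4'-O-(1,1-dimethylallyl) ether
Product: 6, (2S)-5-hydroxy-2-[4-hydroxy-3-(3-methylbut-2-en-1-yl)phenyl]-7-[(triisopropylsilyl)oxy]chroman-4-one
Conditions: degassed o-xylene, 130 °C, 2–4 h, base-washed glassware
Reagents that add atoms: none
Why: Aromatic Claisen [3,3]-sigmatropic rearrangement followed by tautomerisation – the tertiary allyl aryl ether rearranges at moderate temperature with allylic inversion to give the linear prenyl group at the ortho carbon, and the neutral aprotic medium leaves C2 (S) intact.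

**Step 4**
Reactants: 6, 7-O-TIPS-3'-prenylnaringenin; 7, 2-iodoxybenzoic acid (IBX)
Product: 8, (2S)-2-[3,4-dihydroxy-5-(3-methylbut-2-en-1-yl)phenyl]-5-hydroxy-7-[(triisopropylsilyl)oxy]chroman-4-one
Conditions: IBX (1.2 equiv), DMF, 0 °C → rt, 1 h; then aq. Na2S2O4, rt
Reagents that add atoms: IBX, O=C1OI(=O)(O)c2ccccc12 (delivers one O)
Why: IBX ortho-oxygenation of a phenol to the o-quinone with in-situ dithionite reduction to the catechol – oxygen is delivered from the aryloxy-iodane to the only unsubstituted ortho carbon of the electron-rich 2,4-dialkylphenol, while the chelated acyl-deactivated 5-OH, the silyl ether and the trisubstituted alkene are inert at rt and the quinone is reduced before it can tautomerise.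

**Step 5**
Reactants: 8, 7-O-TIPS-sigmoidin B
Product: 9, sigmoidin B, (2S)-2-[3,4-dihydroxy-5-(3-methylbut-2-en-1-yl)phenyl]-5,7-dihydroxychroman-4-one
Conditions: TBAF (1.1 equiv), AcOH (1.5 equiv), THF, 0 °C, 15 min, Ar
Reagents that add atoms: none
Why: Fluoride-mediated desilylation of an aryl silyl ether – the 7-O-Si bond of this acidic phenol cleaves quickly, and the acetic acid buffer prevents phenoxide-driven C2 epimerisation, catechol autoxidation and acid-type cyclisation of the prenyl group onto the 4'-OH.

## Compound list

1 | (2S)-naringenin | Oc1ccc([C@@H]2CC(=O)c3c(O)cc(O)cc3O2)cc1 | starting material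
2 | triisopropylsilyl chloride | CC(C)[Si](Cl)(C(C)C)C(C)C | starting material (reagent)
3 | (2S)-5-hydroxy-2-(4-hydroxyphenyl)-7-(triisopropylsilyloxy)chroman-4-one | Oc1ccc([C@@H]2CC(=O)c3c(O)cc(O[Si](C(C)C)(C(C)C)C(C)C)cc3O2)cc1 | intermediate
4 | tert-butyl (2-methylbut-3-en-2-yl) carbonate | C=CC(C)(C)OC(=O)OC(C)(C)C | starting material (reagent)
5 | (2S)-5-hydroxy-2-{4-[(2-methylbut-3-en-2-yl)oxy]phenyl}-7-(triisopropylsilyloxy)chroman-4-one | C=CC(C)(C)Oc1ccc([C@@H]2CC(=O)c3c(O)cc(O[Si](C(C)C)(C(C)C)C(C)C)cc3O2)cc1 | intermediate
6 | (2S)-5-hydroxy-2-[4-hydroxy-3-(3-methylbut-2-enyl)phenyl]-7-(triisopropylsilyloxy)chroman-4-one | CC(C)=CCc1cc([C@@H]2CC(=O)c3c(O)cc(O[Si](C(C)C)(C(C)C)C(C)C)cc3O2)ccc1O | intermediate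
7 | 2-iodoxybenzoic acid (IBX) | O=C1OI(=O)(O)c2ccccc12 | starting material (reagent)
8 | (2S)-2-[3,4-dihydroxy-5-(3-methylbut-2-enyl)phenyl]-5-hydroxy-7-(triisopropylsilyloxy)chroman-4-one | CC(C)=CCc1cc([C@@H]2CC(=O)c3c(O)cc(O[Si](C(C)C)(C(C)C)C(C)C)cc3O2)cc(O)c1O | intermediate
9 | sigmoidin B | CC(C)=CCc1cc([C@@H]2CC(=O)c3c(O)cc(O)cc3O2)cc(O)c1O | target

## Summary

Total step count: 5. Longest linear sequence: 5 (fully linear from 1).

Steps most likely to fail, with fallbacks:

1. **Step 4 (IBX ortho-hydroxylation).** The transient o-quinone may tautomerise to a quinone methide, which would epimerise C2 or form a chromene from the prenyl group, or it may over-oxidise. Fallback: buy the catechol instead of making it. Start from (2S)-eriodictyol, protect 7-OH as the TIPS ether, mono-O-tert-prenylate the catechol, run the Claisen rearrangement, separate the 5'-prenyl isomer from the 2'-prenyl isomer, and desilylate. This removes the oxidation but gives up regiocontrol at the etherification.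

2. **Step 2 (Pd O-tert-prenylation).** The tertiary ether can re-ionise and drift to the linear O-prenyl ether or to C-allylated products. Fallback: build the ether through the alkyne. Use Cu-catalysed O-propargylation with a 2-methylbut-3-yn-2-yl carbonate or trifluoroacetate (CuCl2 cat., DBU, MeCN, −5 °C), then Lindlar semihydrogenation to 5.

3. **Step 3 (thermal Claisen).** The tertiary ether may lose isoprene, or the o-prenylphenol may cyclise to a chroman. Fallback: make the 4'-O-prenyl (linear) ether by Mitsunobu reaction with prenol, then use an acidic-clay (montmorillonite K10 or Florisil) 1,3-O→C prenyl shift to reach 6 at or near room temperature.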